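Per cent of charged substrate per minute is the unit to watch: delta, theta and gamma climb almost straight in it after a short lag, although the substrates are being consumed, while alpha bends at its end.

| setting | alpha | delta | theta | gamma | maple | elm | cedar | larch |
|---|---|---|---|---|---|---|---|---|
| left-handed substrate | 27 mM | 27 mM | 27 mM | 27 mM | 27 mM | 27 mM | 27 mM | 27 mM |
| right-handed substrate | 27 mM | 27 mM | 27 mM | 27 mM | 27 mM | 27 mM | 27 mM | 27 mM |
| solid reagent | 1.2 equiv | 2.1 equiv | 2.7 equiv | 3 equiv | 3.00 equiv | 3.00 equiv | 3.00 equiv | 1.50 equiv |
| catalyst | 0.5 mol% | 0.5 mol% | 0.5 mol% | 0.34 mol% | 0.5 mol% | 0.15 mol% | 0.5 mol% | 0.5 mol% |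
| temperature | 75 °C | 100 °C | 75 °C | 100 °C | 95 °C | 80 °C | 80 °C | 120 °C |
| remark | run made earlier | run made earlier | run made earlier | run made earlier |  |  |  |  |
| time |  |  |  |  | 25 min | 25 min | 25 min | 25 min |

| run | time / min | left-handed product / % |
|---|---|---|
| alpha | 5.00 | 4.4 |
| alpha | 10.0 | 12.6 |
| alpha | 15.0 | 21.5 |
| alpha | 20.0 | 28.2 |
| alpha | 25.0 | 30.5 |
| delta | 2.00 | 3.0 |
| delta | 4.00 | 6.7 |
| delta | 6.00 | 11.1 |
| delta | 8.00 | 17.1 |
| delta | 10.0 | 19.9 |
| theta | 2.00 | 1.1 |
| theta | 6.00 | 7.2 |
| theta | 12.0 | 15.8 |
| theta | 20.0 | 26.9 |
| theta | 25.0 | 34.3 |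
| gamma | 2.00 | 1.5 |
| gamma | 4.00 | 5.4 |
| gamma | 6.00 | 9.4 |
| gamma | 8.00 | 13.7 |
| gamma | 10.0 | 18.1 |

(each reading ± 0.5 percentage points)

- catalyst is single-handed; left-handed substrate and right-handed substrate are mirror images of each other, charged as a racemate, each of them at the stated concentration
- solid, in amounts per volume of the solution: solid reagent
- what was read earlier has a scatter of 0.5 percentage points, one standard deviation
- at the start none of the solid reagent is in solution

1. the flasks by amount of left-handed product, in percent of the left-handed substrate and right-handed substrate together charged, highest first, at 25 min (maple / elm / cedar / larch)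
2. the amount of left-handed product, in percent of the left-handed substrate and right-handed substrate together charged of the flask you put first, at 25 min
3. the amount of left-handed product, in percent of the left-handed substrate and right-handed substrate together charged of the flask you put last, at 25 min

Solid charge shows no gain in speed: at 20.0 min, alpha with 1.2 equiv stands at 28.2% and theta with 2.7 equiv at 26.9%. Delta and gamma, both at 100 °C, differ in catalyst and also in solid charge; with solid charge taken as without effect, their readings at 10.0 min give one number:

ν = ln(19.9% / 18.1%) / ln(0.5 mol% / 0.34 mol%) = 0.246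

This reading, ν, is the apparent order in catalyst, the power to which the yield follows the loading. An order of one would put the pace on the catalytic step; this low reading points instead to the dissolved part of the solid reagent as the concentration to suspect. Carried from theta to elm's loading, my own reckoning gives:

y(elm) ≈ 34.3% × (0.15 mol% / 0.5 mol%)^ν = 25.5%

One number is not enough, however. ν compares loadings and cannot place larch, with 1.50 equiv at 120 °C, while alpha's last interval gained 2.3 percentage points after 6.7 points in the one before.

The forecast gives maple > cedar > larch > elm, with 45% first and 25% last: “Larch is therefore capped near 37.5%”.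

The flasks give larch > maple > cedar > elm.

    coupling partner + catalyst + left-handed substrate → catalyst + left-handed product (k = 700 M⁻² s⁻¹, Ea = 42.0 kJ mol⁻¹)
    coupling partner + catalyst + right-handed substrate → catalyst + right-handed product (k = 380 M⁻² s⁻¹, Ea = 36.0 kJ mol⁻¹)
    solid reagent ⇌ coupling partner, rate k3*(cs3 - [coupling partner]) while solid is left; crystals form when [coupling partner] > cs3 (solubility = 24.0 mM, k = 0.00190 s⁻¹)
    left-handed substrate ⇌ right-handed substrate (k = 0.00200 s⁻¹, Ea = 96.0 kJ mol⁻¹)
    (constants at 80 °C)

Larch stands first at 51.1% and elm last at 20.9%. At 25.0 min, larch also holds 22.7% of right-handed product, and its solid reagent stands at 0%. Applied to cedar's 37.8%, ν gives 28.1% for elm, which reached 20.9%; the order read between these two flasks is 0.491, higher than ν. Alpha, moved to elm's loading, gets 23.3% from ν and actually gives 18.2%.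

All runs come from a simulation for substances that don't exist; the scatter is artificial.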